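Set against twins, E and Q made side by side from G, whose ratio would stand level through a run, our runs climb steeply. That level ratio is the zero of our scale.

| flask | G | J | remark | time |
|---|---|---|---|---|
| red | 0.62 M | 0.55 equiv (fed, over 20 min) | run made earlier; the fed solution adds 0.20 times the starting volume |  |
| amber | 0.62 M | 0.83 equiv (fed, over 20 min) | run made earlier; the fed solution adds 0.20 times the starting volume |  |
| grey | 1.2 M | 1.1 equiv (fed, over 20 min) | run made earlier; the fed solution adds 0.20 times the starting volume |  |
| flask | 0.62 M | 1.10 equiv (fed, over 20 min) | the fed solution adds 0.20 times the starting volume | 1.5 h |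

| run | time / min | G / % | Q / % | E / % |
|---|---|---|---|---|
| red | 6.00 | 95.7 | 4.6 | 0.1 |
| red | 8.00 | 92.9 | 5.6 | 1.1 |
| red | 12.0 | 88.5 | 10.1 | 1.2 |
| red | 20.0 | 78.4 | 17.2 | 3.6 |
| red | 30.0 | 67.7 | 24.6 | 8.4 |
| red | 50.0 | 54.0 | 25.7 | 20.8 |
| red | 80.0 | 45.9 | 19.0 | 35.1 |
| amber | 10.0 | 89.3 | 10.3 | 1.4 |
| amber | 20.0 | 73.9 | 22.0 | 5.3 |
| amber | 30.0 | 59.6 | 29.5 | 11.2 |
| amber | 40.0 | 50.6 | 31.1 | 17.6 |
| amber | 50.0 | 42.7 | 31.4 | 25.4 |
| amber | 60.0 | 36.9 | 29.9 | 32.0 |
| amber | 80.0 | 29.8 | 24.6 | 45.1 |
| grey | 6.00 | 91.4 | 8.2 | 0.7 |
| grey | 10.0 | 83.4 | 15.1 | 1.4 |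
| grey | 20.0 | 61.1 | 30.4 | 7.6 |
| grey | 40.0 | 33.9 | 41.4 | 24.9 |
| grey | 80.0 | 13.9 | 28.2 | 57.5 |

(readings scatter by 0.5 percentage points)

- the state of affairs at 1.5 h: stopped, and by what, or still going (all of G has reacted / J has run out first / forward and back rates have come level / it is still moving)
- how much of the G has reacted by 1.5 h
- how much Q there is at 1.5 h, in percent of the G charged
- how much E there is at 1.5 h, in percent of the G charged

- every charge counts on the volume at the start, and the solution that is fed holds the whole dose
- the reaction counts as stopped when no species that holds the G changes by six tenths of a point or more over the second half of the time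

We read column E against column Q. In red, E over Q goes from 0.209 at 20.0 min to 1.85 at 80.0 min. In amber it goes from 0.241 to 1.83 over the same times, and in grey from 0.250 to 2.04. So these are no twins: E grows out of Q.

Next we divide the E gained per minute by the mean Q standing over a late stretch. Grey, from 40.0 min to 80.0 min, gives 0.0234 min⁻¹. This passing share, the part of the standing Q that turns into E each minute, is the usual first-order rate constant. Amber, from 40.0 min to 80.0 min, gives 0.0247 min⁻¹, though grey holds twice the G of amber.

So E in a flask is the passing share times the minutes times the mean Q. The forecast answers it is still moving, gives E 57% (53% to 61%), Q 24.8% (22.5% to 27.5%) and conversion 81.8% (78% to 85%), and says “everything is changing, so the reaction is still moving”. By our rule, that E asks for a mean Q of 27.1% over 1.5 h.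

The flask gives: it is still moving, conversion 82.0%, Q 25.0%, E 57.0%.

    G + J → Q, rate k1*[G]*[J]^0.5 (k = 0.0400 L⁰·⁵ mol⁻⁰·⁵ min⁻¹)
    Q → E (k = 0.0230 min⁻¹)

The flask is still moving because we read it at 1.5 h and not ten times later: the conversion is 82.0% at 1.5 h and >99.9% at 15.0 h. From 0.750 h to 1.5 h the passing share predicts a gain in E of 32 percentage points, and the flask gains 33 points. With the rest of the flask held, E has moved 5 points, which is already outside the forecast's range, when J goes to 0.879 equiv or 1.42 equiv.

Read at 50 min, the same flask should hold E at 28.7% by the passing share, and it holds 28.6%.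

The readings were computed from invented constants; noise was put on by code.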